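## Analysis of the target

Target 20 is a 2,3-dihydrobenzofuran neolignan. Ring A (C3a, C4, C5, C6, C7, C7a) is fused to a dihydrofuran ring (O1, C2, C3). C2 carries a 3,4-dimethoxyphenyl (veratryl) group, C3 a methyl group, C7 a methoxy group and C5 an (E)-3-hydroxyprop-1-enyl chain. The only stereocentres are C2 (S) and C3 (S); they are adjacent, and the aryl and methyl groups are trans on the five-membered ring. The C2–O1 bond is a benzylic aryl ether next to an electron-rich arene and ionises easily under acid. The cinnamyl alcohol is acid- and oxidation-sensitive, and all aromatic units are electron-rich. The synthesis is hard for two reasons: two contiguous benzylic-type centres must be set in absolute terms, and ring A is 1,2,3,5-tetrasubstituted with two neighbouring oxygens. The plan rests on the pattern O1 on C7a, oxygen on the adjacent C7, and carbon (C3) on C3a. This is the pattern obtained when a 2-substituted furan, tethered through two carbons and an oxygen to a terminal alkyne, is isomerised to a phenol. Furan C2 becomes C3a, the alkyne carbons become C7a and C7, the furan oxygen moves to C7, and furan C3, C4 and C5 become C4, C5 and C6.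

## Retrosynthetic reasoning

**Side chain (20 ⇒ 19 ⇒ 17 + 18).** The C=C bond of the propenol chain is cut. Allylic alcohol 20 is the 1,2-reduction product of cinnamate 19, which comes from aldehyde 17 and phosphonate 18. The cut is made here because a conjugated allylic alcohol, or a vinylfuran that would lead to it, would be a liability in the metal-catalysed steps. What is gained is that ring A needs only a one-carbon substituent at C5. The forward steps have to give the E alkene and reduce the ester without touching the alkene.

**Adjustments at C5 and C7 (17 ⇒ 16 ⇒ 15 ⇒ 14).** The aldehyde goes back to benzylic alcohol 16, this to silyl ether 15, and the C7 methyl ether to phenol 14. The O–CH3 bond is cut because the ring-forming step delivers a free hydroxyl at C7.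

**Both rings (14 ⇒ 11).** The bonds C3a–C7a and C6–C7 are cut, and the C7 oxygen is returned to its place as the furan oxygen between C3a and C6. This opens ring A and the dihydrofuran together and leaves furan–ynol ether 11. It is the central disconnection for three reasons: the forward reaction is an isomerisation with no change in oxidation level, the two stereocentres are not involved, and every ring-A substituent is encoded in simple groups. The furan 4-substituent becomes the C5 handle and the ether oxygen becomes O1. The forward reaction has to direct furan C2 onto the oxygen-bearing alkyne carbon and open the arene oxide so that the hydroxyl ends on C7.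

**Ynol ether (11 ⇒ 8 ⇒ 6 + 7).** The O–C(sp) bond is cut. The two alkyne carbons come from 7 through dichlorovinyl ether 8. Only the O–H bond of alcohol 6 reacts, so the configuration at the carbinol carbon is carried over unchanged.

**Carbinol centre (6 ⇒ 5).** The alcohol goes back to ketone 5. The α-centre of 5 lies between a carbonyl and a furan and is configurationally labile. This is used: an asymmetric reduction with dynamic kinetic resolution should set both centres from racemic 5 in one step.

**Cα–furan bond (5 ⇒ 3 + 4).** The bond between the ketone α-carbon and furan C2 is cut, which leads to ketone 4 and bromofuran 3. The cut joins two simple pieces, and the future C3 methyl group is present in 4 from the start.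

**Furan piece (3 ⇒ 2 ⇒ 1).** Silyl ether 3 comes from alcohol 2, and 2 from ester 1 by reduction.

## Alternatives that were turned down

**Alternative 1:** The disconnection cuts C2–aryl and C3–C3a across a propenyl unit and closes no ring. In the forward key step an ate complex is formed from (E)-prop-1-enyl B(mac) boronate A2 and (3,4-dimethoxyphenyl)lithium A3. Under a palladium/ferrocenyl-bisphosphine catalyst it undergoes a 1,2-boron shift and couples with aryl bromide A4, giving boronate A1.
- For it: it is a convergent three-component coupling, both stereocentres come from one catalyst-controlled, stereospecific anti addition, and ring A is bought with its oxygens in place.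
- Against it: β-substituted alkenyl ate complexes are at the demanding end of this coupling, and A4 is hindered by its ortho acetal ether. The ring oxygen has to come from the ring-A phenol, so the C2–O1 bond must be made by substitution at the benzylic carbinol obtained after C–B oxidation. Inversion would give the cis ring, so closure has to go through the benzylic cation. The C2 configuration bought with the catalyst is thereby erased, and only C3 counts.
- Comparison: on convergence and on setting stereochemistry in one step it is as strong as or stronger than the chosen plan, and probably shorter. The chosen plan offers in its place a C2–O bond that is made as a defined alcohol and never broken, and a ring A built by isomerisation without phenol protecting groups.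

**Alternative 2:** The disconnection is at C3–C3a, made by a 1,2-shift of ring-A carbon C4a in a flavanone. In the forward key step a hypervalent iodine oxidant in acidic orthoformate contracts flavanone A6 to the trans ester A5.
- For it: A6 comes from two cheap aromatic building blocks through a chalcone, ring A already carries the C7 methoxy group and a bromide for the side chain, and the trans relationship is the thermodynamic one.
- Against it: enantioenriched flavanones racemise by reversible ring-opening to the chalcone, and the key step is run in strong acid. The electron-rich veratryl group on C2 is itself a good migrating group and competes with ring A. C3 emerges as an ester on an epimerisable centre and needs about three redox steps to become the methyl group.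
- Comparison: it is stronger on cost of materials and has no ring-A regiochemistry question. It is weaker on stereochemical integrity and oxidation-state economy. The chosen plan has the C3 methyl group present from ketone 4 and sets both centres in a configurationally stable alcohol.

**Alternative 3:** The disconnection cuts C3a–C4 and C7a–C7; ring A comes from a 2-pyrone. In the forward key step silyl ketene acetal A9 and pyrone A8 undergo an inverse-demand [4+2] cycloaddition, then lose CO2 and silanol to give arene A7.
- For it: it also builds ring A from scratch, the stereocentres sit in a robust trans lactone and are spectators, the reaction is thermal and metal-free, and the C5 ester is a direct handle for the side chain.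
- Against it: C7 emerges as a bromide, so a late C–O coupling ortho to O1 on a hindered, electron-rich ring is needed. At the ketal carbon C7a the aromatisation can expel either the silyloxy group or the ring oxygen, and the second path opens the dihydrofuran. The enantiopure lactone itself takes several steps.
- Comparison: the ring-forming event is arguably more robust than an acid-sensitive ynol ether, and the step count is similar. The chosen plan delivers the C7 oxygen directly in the ring-forming step and keeps O1–C2 intact throughout.

Key step: step 7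

Assumption: compound 1 is taken as a purchasable building block. Species bound to Pd, Ru or Au inside a catalytic cycle are described in the Why lines and are not numbered; discrete stoichiometric or metal-free intermediates are numbered.

## Route

Step 1
Reactants: 1 methyl 5-bromofuran-3-carboxylate
Product: 2 (5-bromofuran-3-yl)methanol
Conditions: i-Bu2AlH (2.2 equiv), CH2Cl2, −78 → 0 °C; aq. potassium sodium tartrate
Reagents that add atoms: none
Why: Ester-to-alcohol reduction with an aluminium hydride; two hydride equivalents take the furoate to the primary alcohol, and the furan C–Br bond is inert to i-Bu2AlH at low temperature.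

Step 2
Reactants: 2 (5-bromofuran-3-yl)methanol
Product: 3 [(5-bromofuran-3-yl)methoxy](tert-butyl)dimethylsilane
Conditions: TBSCl, imidazole, CH2Cl2, 0 °C → rt
Reagents that add atoms: tert-butyldimethylsilyl chloride (TBSCl), CC(C)(C)[Si](C)(C)Cl
Why: Imidazole-promoted silylation of a primary alcohol; the TBS ether removes the only acidic hydrogen before the base-mediated steps and tolerates alkoxide bases and alkyllithium at low temperature.

Step 3
Reactants: 3 [(5-bromofuran-3-yl)methoxy](tert-butyl)dimethylsilane; 4 1-(3,4-dimethoxyphenyl)propan-1-one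
Product: 5 rac-2-[4-({[tert-butyl(dimethyl)silyl]oxy}methyl)furan-2-yl]-1-(3,4-dimethoxyphenyl)propan-1-one
Conditions: Pd(OAc)2 (2 mol %), XPhos (4 mol %), NaOt-Bu, toluene, 70 °C
Reagents that add atoms: none
Why: Palladium-catalysed α-arylation of a ketone enolate (Buchwald–Hartwig type): zerovalent palladium inserts into the furan C–Br bond, the sodium enolate of 4 transmetalates and the bulky XPhos complex undergoes reductive elimination. The product is held as a hindered tetrasubstituted enolate, which should prevent a second arylation; the new centre is formed racemic and is corrected in step 4.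

Step 4
Reactants: 5 rac-2-[4-({[tert-butyl(dimethyl)silyl]oxy}methyl)furan-2-yl]-1-(3,4-dimethoxyphenyl)propan-1-one
Product: 6 (1S,2R)-2-[4-({[tert-butyl(dimethyl)silyl]oxy}methyl)furan-2-yl]-1-(3,4-dimethoxyphenyl)propan-1-ol
Conditions: RuCl(p-cymene)[(S,S)-TsDPEN] (2 mol %), HCO2H/Et3N (1:3), DMF, 40 °C
Reagents that add atoms: none
Why: Noyori–Ikariya asymmetric transfer hydrogenation run as a dynamic kinetic resolution: the α-hydrogen between carbonyl and furan exchanges through the enol in the amine-rich medium, so the enantiomers of 5 interconvert while the (S,S)-catalyst delivers hydride to the Re face, giving the 1S carbinol as for aryl alkyl ketones. The ketone enantiomer whose Felkin–Anh-preferred face (hydride anti to the furyl group) is that same face should be reduced faster, giving the syn (1S,2R) alcohol.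

Step 5
Reactants: 6 (1S,2R)-2-[4-({[tert-butyl(dimethyl)silyl]oxy}methyl)furan-2-yl]-1-(3,4-dimethoxyphenyl)propan-1-ol; 7 trichloroethylene
Product: 8 tert-butyl({5-[(1S,2R)-1-{[(E)-1,2-dichloroethenyl]oxy}-1-(3,4-dimethoxyphenyl)propan-2-yl]furan-3-yl}methoxy)dimethylsilane
Conditions: KH (2.2 equiv), THF, 0 °C; 7 (1.2 equiv), −50 °C → rt
Reagents that add atoms: none
Why: First stage of the Greene ynol ether synthesis: the potassium alkoxide of 6 adds to dichloroacetylene, formed in the flask from 7 by base-induced loss of HCl, and protonation of the vinyl anion gives the (E)-1,2-dichlorovinyl ether. Only the O–H bond reacts, so neither stereocentre is touched.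

Step 6
Reactants: 8 tert-butyl({5-[(1S,2R)-1-{[(E)-1,2-dichloroethenyl]oxy}-1-(3,4-dimethoxyphenyl)propan-2-yl]furan-3-yl}methoxy)dimethylsilane
Product: 11 tert-butyl({5-[(1S,2R)-1-(3,4-dimethoxyphenyl)-1-(ethynyloxy)propan-2-yl]furan-3-yl}methoxy)dimethylsilane, via chloroalkynyl ether 9 (not isolated), via lithium alkynyl ether 10 (not isolated)
Conditions: n-BuLi (2.3 equiv), THF, −78 → −40 °C; MeOH, −78 °C; cold work-up, used at once
Reagents that add atoms: none
Why: Second stage of the Greene sequence: n-BuLi eliminates HCl to give chloroalkyne 9, chlorine–lithium exchange gives acetylide 10, and methanol protonates it at −78 °C. The low temperature should avoid furan lithiation and sigmatropic rearrangement of the benzylic ynol ether.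

Step 7
Reactants: 11 tert-butyl({5-[(1S,2R)-1-(3,4-dimethoxyphenyl)-1-(ethynyloxy)propan-2-yl]furan-3-yl}methoxy)dimethylsilane
Product: 14 (2S,3S)-5-({[tert-butyl(dimethyl)silyl]oxy}methyl)-2-(3,4-dimethoxyphenyl)-3-methyl-2,3-dihydro-1-benzofuran-7-ol, via oxepine 12 (not isolated), via arene oxide 13 (not isolated)
Conditions: Ph3PAuNTf2 (3 mol %), CH2Cl2, 4 Å MS, −20 °C → rt
Reagents that add atoms: none
Why: Ph3PAu+ (monovalent gold) binds the terminal ynol ether, which the ether oxygen polarises like a ketene oxonium, so the oxygen-bearing alkyne carbon (future C7a) is the electrophilic site. Furan C2 attacks it in a 5-exo-dig closure that forms C3a–C7a and the dihydrofuran ring, and the gold-bound cyclopropyl carbene so formed fragments, with cleavage of the furan C2–O bond, to a (Z)-dienal carrying a gold carbene at the future C7. The aldehyde oxygen adds to that carbene carbon and releases the catalyst to give oxepine 12, whose 6π electrocyclic closure to arene oxide 13 forms C6–C7 and closes ring A. Opening of the epoxide at C6 gives a cation delocalised onto C7a, where O1 stabilises it, so the oxygen stays on C7 and loss of the C7 proton gives phenol 14. The closest known reaction type is the gold-catalysed furan–yne phenol synthesis, which includes alkynyl ether tethers that give 7-hydroxy-2,3-dihydrobenzofurans. No stereocentre is formed: C2 and C3 are sp3 spectators that keep their geometry, and the C3 descriptor changes from R in 11 to S in 14 only because the furan carbon becomes an arene carbon in the priority ranking. The step needs the furan to react faster than the veratryl ring and faster than ionisation of the benzylic C–O bond; the higher nucleophilicity of the furan, the five-membered transition state and the low temperature should secure this, and the furan 4-substituent ends up at C5.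

Step 8
Reactants: 14 (2S,3S)-5-({[tert-butyl(dimethyl)silyl]oxy}methyl)-2-(3,4-dimethoxyphenyl)-3-methyl-2,3-dihydro-1-benzofuran-7-ol
Product: 15 tert-butyl{[(2S,3S)-2-(3,4-dimethoxyphenyl)-7-methoxy-3-methyl-2,3-dihydro-1-benzofuran-5-yl]methoxy}dimethylsilane
Conditions: MeI, K2CO3, acetone, 40 °C
Reagents that add atoms: iodomethane (MeI), CI
Why: Williamson O-methylation of the phenol; the silyl ether and the benzylic ring ether are stable to carbonate base.

Step 9
Reactants: 15 tert-butyl{[(2S,3S)-2-(3,4-dimethoxyphenyl)-7-methoxy-3-methyl-2,3-dihydro-1-benzofuran-5-yl]methoxy}dimethylsilane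
Product: 16 [(2S,3S)-2-(3,4-dimethoxyphenyl)-7-methoxy-3-methyl-2,3-dihydro-1-benzofuran-5-yl]methanol
Conditions: Bu4NF, THF, 0 °C → rt
Reagents that add atoms: none
Why: Fluoride cleavage of the primary TBS ether, driven by the Si–F bond; the non-acidic conditions leave the C2–O1 bond intact.

Step 10
Reactants: 16 [(2S,3S)-2-(3,4-dimethoxyphenyl)-7-methoxy-3-methyl-2,3-dihydro-1-benzofuran-5-yl]methanol
Product: 17 (2S,3S)-2-(3,4-dimethoxyphenyl)-7-methoxy-3-methyl-2,3-dihydro-1-benzofuran-5-carbaldehyde
Conditions: MnO2 (activated, excess), CH2Cl2, rt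
Reagents that add atoms: none
Why: Selective oxidation of a benzylic alcohol to the aldehyde with activated MnO2, which does not over-oxidise and should not affect the electron-rich arenes or the stereocentres.

Step 11
Reactants: 17 (2S,3S)-2-(3,4-dimethoxyphenyl)-7-methoxy-3-methyl-2,3-dihydro-1-benzofuran-5-carbaldehyde; 18 triethyl phosphonoacetate
Product: 19 ethyl (2E)-3-[(2S,3S)-2-(3,4-dimethoxyphenyl)-7-methoxy-3-methyl-2,3-dihydro-1-benzofuran-5-yl]prop-2-enoate
Conditions: NaH, THF, 0 °C → rt
Reagents that add atoms: none
Why: Horner–Wadsworth–Emmons olefination with a stabilised phosphonate anion; reversible addition and elimination through the favoured oxaphosphetane should give the E cinnamate.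

Step 12
Reactants: 19 ethyl (2E)-3-[(2S,3S)-2-(3,4-dimethoxyphenyl)-7-methoxy-3-methyl-2,3-dihydro-1-benzofuran-5-yl]prop-2-enoate
Product: 20 (2E)-3-[(2S,3S)-2-(3,4-dimethoxyphenyl)-7-methoxy-3-methyl-2,3-dihydro-1-benzofuran-5-yl]prop-2-en-1-ol
Conditions: i-Bu2AlH (2.5 equiv), CH2Cl2, −78 °C; aq. potassium sodium tartrate
Reagents that add atoms: none
Why: 1,2-Reduction of the α,β-unsaturated ester with i-Bu2AlH at −78 °C should give the allylic alcohol without conjugate reduction, with the alkene geometry and both stereocentres retained.

## Compound list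

1 | methyl 5-bromofuran-3-carboxylate | COC(=O)c1coc(Br)c1 | starting material
2 | (5-bromofuran-3-yl)methanol | OCc1coc(Br)c1 | intermediate
3 | [(5-bromofuran-3-yl)methoxy](tert-butyl)dimethylsilane | CC(C)(C)[Si](C)(C)OCc1coc(Br)c1 | intermediate
4 | 1-(3,4-dimethoxyphenyl)propan-1-one (3',4'-dimethoxypropiophenone) | CCC(=O)c1ccc(OC)c(OC)c1 | starting material
5 | rac-2-[4-({[tert-butyl(dimethyl)silyl]oxy}methyl)furan-2-yl]-1-(3,4-dimethoxyphenyl)propan-1-one | COc1ccc(C(=O)C(C)c2cc(CO[Si](C)(C)C(C)(C)C)co2)cc1OC | intermediate
6 | (1S,2R)-2-[4-({[tert-butyl(dimethyl)silyl]oxy}methyl)furan-2-yl]-1-(3,4-dimethoxyphenyl)propan-1-ol | COc1ccc([C@@H](O)[C@@H](C)c2cc(CO[Si](C)(C)C(C)(C)C)co2)cc1OC | intermediate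
7 | trichloroethylene (1,1,2-trichloroethene) | ClC=C(Cl)Cl | starting material
8 | tert-butyl({5-[(1S,2R)-1-{[(E)-1,2-dichloroethenyl]oxy}-1-(3,4-dimethoxyphenyl)propan-2-yl]furan-3-yl}methoxy)dimethylsilane | COc1ccc([C@@H](O/C(Cl)=C\Cl)[C@@H](C)c2cc(CO[Si](C)(C)C(C)(C)C)co2)cc1OC | intermediate
9 | tert-butyl({5-[(1S,2R)-1-[(chloroethynyl)oxy]-1-(3,4-dimethoxyphenyl)propan-2-yl]furan-3-yl}methoxy)dimethylsilane (chloroalkynyl ether) | COc1ccc([C@@H](OC#CCl)[C@@H](C)c2cc(CO[Si](C)(C)C(C)(C)C)co2)cc1OC | intermediate (not isolated)
10 | lithium acetylide of 11, {[(1S,2R)-2-[4-({[tert-butyl(dimethyl)silyl]oxy}methyl)furan-2-yl]-1-(3,4-dimethoxyphenyl)propoxy]ethynyl}lithium | COc1ccc([C@@H](OC#C[Li])[C@@H](C)c2cc(CO[Si](C)(C)C(C)(C)C)co2)cc1OC | intermediate (not isolated)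
11 | tert-butyl({5-[(1S,2R)-1-(3,4-dimethoxyphenyl)-1-(ethynyloxy)propan-2-yl]furan-3-yl}methoxy)dimethylsilane | COc1ccc([C@@H](OC#C)[C@@H](C)c2cc(CO[Si](C)(C)C(C)(C)C)co2)cc1OC | intermediate
12 | oxepine: the 2,3-dihydrofuro[2,3-c]oxepine in which an oxygen bridges C6 and C7 of the future ring A, with the (2S)-veratryl, (3S)-methyl and TBSOCH2 groups of 14 | COc1ccc([C@H]2OC3=COC=C(CO[Si](C)(C)C(C)(C)C)C=C3[C@@H]2C)cc1OC | intermediate (not isolated)
13 | arene oxide: the C6–C7 epoxide (benzene oxide) valence tautomer of 12, configuration at C6 and C7 not defined | COc1ccc([C@H]2OC3=C(C=C(CO[Si](C)(C)C(C)(C)C)C4OC34)[C@@H]2C)cc1OC | intermediate (not isolated)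
14 | (2S,3S)-5-({[tert-butyl(dimethyl)silyl]oxy}methyl)-2-(3,4-dimethoxyphenyl)-3-methyl-2,3-dihydro-1-benzofuran-7-ol | COc1ccc([C@H]2Oc3c(O)cc(CO[Si](C)(C)C(C)(C)C)cc3[C@@H]2C)cc1OC | intermediate
15 | tert-butyl{[(2S,3S)-2-(3,4-dimethoxyphenyl)-7-methoxy-3-methyl-2,3-dihydro-1-benzofuran-5-yl]methoxy}dimethylsilane | COc1ccc([C@H]2Oc3c(OC)cc(CO[Si](C)(C)C(C)(C)C)cc3[C@@H]2C)cc1OC | intermediate
16 | [(2S,3S)-2-(3,4-dimethoxyphenyl)-7-methoxy-3-methyl-2,3-dihydro-1-benzofuran-5-yl]methanol | COc1ccc([C@H]2Oc3c(OC)cc(CO)cc3[C@@H]2C)cc1OC | intermediate
17 | (2S,3S)-2-(3,4-dimethoxyphenyl)-7-methoxy-3-methyl-2,3-dihydro-1-benzofuran-5-carbaldehyde | COc1ccc([C@H]2Oc3c(OC)cc(C=O)cc3[C@@H]2C)cc1OC | intermediate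
18 | triethyl phosphonoacetate | CCOC(=O)CP(=O)(OCC)OCC | starting material
19 | ethyl (2E)-3-[(2S,3S)-2-(3,4-dimethoxyphenyl)-7-methoxy-3-methyl-2,3-dihydro-1-benzofuran-5-yl]prop-2-enoate | COc1ccc([C@H]2Oc3c(OC)cc(/C=C/C(=O)OCC)cc3[C@@H]2C)cc1OC | intermediate
20 | (2E)-3-[(2S,3S)-2-(3,4-dimethoxyphenyl)-7-methoxy-3-methyl-2,3-dihydro-1-benzofuran-5-yl]prop-2-en-1-ol | COc1ccc([C@H]2Oc3c(OC)cc(/C=C/CO)cc3[C@@H]2C)cc1OC | target

## Step count and least certain steps

Total: 12 steps. Longest linear sequence: 12 steps (1 → 20); compounds 4, 7 and 18 enter as purchased materials.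

**Step 7 (key step).** Several processes can divert the gold-activated ynol ether before the furan closes onto it:
- ionisation of the veratryl C–O bond, with loss or 1,3-shift of the benzylic group;
- thermal sigmatropic rearrangement into the veratryl ring;
- hydration by adventitious water;
- attack by the veratryl ring instead of the furan.

In addition, the arene oxide could open toward C6 and put the hydroxyl in the wrong place.

The fallback gives up the furan as the source of ring A and closes the C2–O1 bond last. It sets out from 4 and returns at 16. Commercial methyl 3-bromo-4-hydroxy-5-methoxybenzoate F1 is protected (MOMCl, i-Pr2NEt) as methyl 3-bromo-5-methoxy-4-(methoxymethoxy)benzoate F2. α-Arylation of 4 with F2 (Pd(OAc)2, XPhos, K3PO4, toluene) should give racemic methyl 3-[1-(3,4-dimethoxyphenyl)-1-oxopropan-2-yl]-5-methoxy-4-(methoxymethoxy)benzoate F3. Transfer hydrogenation under the conditions of step 4 should give methyl 3-[(1S,2S)-1-(3,4-dimethoxyphenyl)-1-hydroxypropan-2-yl]-5-methoxy-4-(methoxymethoxy)benzoate F4. HCl in methanol then removes the acetal and ionises the veratryl carbinol, and the phenol should capture the cation anti to the C3 methyl group. This gives methyl (2S,3S)-2-(3,4-dimethoxyphenyl)-7-methoxy-3-methyl-2,3-dihydro-1-benzofuran-5-carboxylate F5, and i-Bu2AlH reduces F5 to 16.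

**Step 4.** Enolisation may be slow compared with reduction, or the Felkin–Anh preference may not match the catalyst, so that the dynamic resolution gives low diastereoselectivity. The fallback replaces it by substrate control plus resolution; it sets out from 5 and returns at 6. LiBH(s-Bu)3 in THF at −78 °C should give the racemic syn alcohol, that is 6 together with its enantiomer (1R,2S)-2-[4-({[tert-butyl(dimethyl)silyl]oxy}methyl)furan-2-yl]-1-(3,4-dimethoxyphenyl)propan-1-ol F6. The two are separated by preparative chromatography on a chiral stationary phase, and F6 is oxidised back to 5 (Dess–Martin periodinane) and recycled.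

**Step 3.** The electron-rich 2-bromofuran may decompose or lose bromine reductively before coupling, or the furylpalladium species may stall the catalyst. The fallback reverses the polarity; it sets out from 4 and 3 and returns at 5. Ketone 4 is brominated with CuBr2 to racemic 2-bromo-1-(3,4-dimethoxyphenyl)propan-1-one F7. Bromofuran 3 is converted by bromine–lithium exchange (n-BuLi, −78 °C) into [4-({[tert-butyl(dimethyl)silyl]oxy}methyl)furan-2-yl]lithium F8 and then with ZnCl2 into chloro[4-({[tert-butyl(dimethyl)silyl]oxy}methyl)furan-2-yl]zinc F9. A nickel-catalysed Negishi arylation of the secondary α-bromoketone (NiCl2·glyme, pybox ligand, THF/glyme, −30 °C) joins F7 and F9 to give 5.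

**Step 6.** The benzylic ynol ether may rearrange or eliminate (retro-ene loss of ketene) during work-up and storage. The fallback carries the alkyne as a more robust C-silyl derivative; it sets out from 8 and returns at 11. After the n-BuLi treatment, acetylide 10 is quenched with Me3SiCl instead of methanol to give tert-butyl({5-[(1S,2R)-1-(3,4-dimethoxyphenyl)-1-{[(trimethylsilyl)ethynyl]oxy}propan-2-yl]furan-3-yl}methoxy)dimethylsilane F10, which can be purified and stored cold. The C–Si bond is cleaved with K2CO3 in MeOH at 0 °C immediately before step 7, and crude 11 is passed through basic alumina and used directly.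

## Further compounds

F1 | step 7 | methyl 3-bromo-4-hydroxy-5-methoxybenzoate | COC(=O)c1cc(Br)c(O)c(OC)c1
F2 | step 7 | methyl 3-bromo-5-methoxy-4-(methoxymethoxy)benzoate | COCOc1c(Br)cc(C(=O)OC)cc1OC
F3 | step 7 | rac-methyl 3-[1-(3,4-dimethoxyphenyl)-1-oxopropan-2-yl]-5-methoxy-4-(methoxymethoxy)benzoate | COc1ccc(C(=O)C(C)c2cc(C(=O)OC)cc(OC)c2OCOC)cc1OC
F4 | step 7 | methyl 3-[(1S,2S)-1-(3,4-dimethoxyphenyl)-1-hydroxypropan-2-yl]-5-methoxy-4-(methoxymethoxy)benzoate | COc1ccc([C@@H](O)[C@@H](C)c2cc(C(=O)OC)cc(OC)c2OCOC)cc1OC
F5 | step 7 | methyl (2S,3S)-2-(3,4-dimethoxyphenyl)-7-methoxy-3-methyl-2,3-dihydro-1-benzofuran-5-carboxylate | COc1ccc([C@H]2Oc3c(OC)cc(C(=O)OC)cc3[C@@H]2C)cc1OC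
F6 | step 4 | (1R,2S)-2-[4-({[tert-butyl(dimethyl)silyl]oxy}methyl)furan-2-yl]-1-(3,4-dimethoxyphenyl)propan-1-ol | COc1ccc([C@H](O)[C@H](C)c2cc(CO[Si](C)(C)C(C)(C)C)co2)cc1OC
F7 | step 3 | rac-2-bromo-1-(3,4-dimethoxyphenyl)propan-1-one | CC(Br)C(=O)c1ccc(OC)c(OC)c1
F8 | step 3 | [4-({[tert-butyl(dimethyl)silyl]oxy}methyl)furan-2-yl]lithium | [Li]c1cc(CO[Si](C)(C)C(C)(C)C)co1
F9 | step 3 | chloro[4-({[tert-butyl(dimethyl)silyl]oxy}methyl)furan-2-yl]zinc | Cl[Zn]c1cc(CO[Si](C)(C)C(C)(C)C)co1
F10 | step 6 | tert-butyl({5-[(1S,2R)-1-(3,4-dimethoxyphenyl)-1-{[(trimethylsilyl)ethynyl]oxy}propan-2-yl]furan-3-yl}methoxy)dimethylsilane | COc1ccc([C@@H](OC#C[Si](C)(C)C)[C@@H](C)c2cc(CO[Si](C)(C)C(C)(C)C)co2)cc1OC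
A1 | alternative 1 | (1S,2R)-1-(3,4-dimethoxyphenyl)-2-[5-(1,3-dioxolan-2-yl)-3-methoxy-2-(methoxymethoxy)phenyl]propyl B(mac) boronate | C[C@]12OB([C@H](c3ccc(OC)c(OC)c3)[C@@H](C)c3cc(C4OCCO4)cc(OC)c3OCOC)O[C@@]1(C)c1cccc3cccc2c13
A2 | alternative 1 | (E)-prop-1-enyl B(mac) boronate | C[C@]12OB(/C=C/C)O[C@@]1(C)c1cccc3cccc2c13
A3 | alternative 1 | (3,4-dimethoxyphenyl)lithium | [Li]c1ccc(OC)c(OC)c1
A4 | alternative 1 | 2-[3-bromo-5-methoxy-4-(methoxymethoxy)phenyl]-1,3-dioxolane | COCOc1c(Br)cc(C2OCCO2)cc1OC
A5 | alternative 2 | methyl (2S,3S)-5-bromo-2-(3,4-dimethoxyphenyl)-7-methoxy-2,3-dihydro-1-benzofuran-3-carboxylate | COc1ccc([C@H]2Oc3c(OC)cc(Br)cc3[C@@H]2C(=O)OC)cc1OC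
A6 | alternative 2 | (2S)-6-bromo-2-(3,4-dimethoxyphenyl)-8-methoxy-2,3-dihydro-4H-chromen-4-one | COc1ccc([C@H]2Oc3c(OC)cc(Br)cc3C(=O)C2)cc1OC
A7 | alternative 3 | methyl (2S,3S)-7-bromo-2-(3,4-dimethoxyphenyl)-3-methyl-2,3-dihydro-1-benzofuran-5-carboxylate | COc1ccc([C@H]2Oc3c(Br)cc(C(=O)OC)cc3[C@@H]2C)cc1OC
A8 | alternative 3 | methyl 3-bromo-2-oxo-2H-pyran-5-carboxylate | COC(=O)C1=COC(=O)C(Br)=C1
A9 | alternative 3 | tert-butyl{[(4S,5S)-5-(3,4-dimethoxyphenyl)-4-methyl-4,5-dihydrofuran-2-yl]oxy}dimethylsilane | COc1ccc([C@H]2OC(O[Si](C)(C)C(C)(C)C)=C[C@@H]2C)cc1OC
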